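How much faster does the flask make target at 5.0 % conversion if free catalyst is charged twice over, or at 8.0 mM?

- factor on the rate of making target when 5.0 % of the starting material are converted if free catalyst is charged twice over
- factor on the rate when 5.0 % of the starting material are converted if free catalyst is charged at 8.0 mM instead

| flask | starting material | free catalyst | remark |
|---|---|---|---|
| autumn | 0.30 M | 1.5 mM | the very flask that is asked about, followed so far |
| noon | 0.15 M | 1.5 mM | run made earlier |
| flask | 0.30 M | 1.5 mM |  |

- autumn (time / h: target / %, starting material / %): 1.50: 28.7, 70.7; 3.00: 50.5, 49.9; 5.00: 68.2, 32.5; 6.00: 73.9, 25.9; 8.00: 83.0, 17.7; 10.0: 88.7, 11.1; 12.0: 91.8, 7.7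
- noon (time / h: target / %, starting material / %): 1.33: 26.8, 73.6; 4.00: 59.6, 40.0; 6.00: 74.2, 25.6; 10.0: 88.7, 10.7; 15.0: 96.4, 3.9; 20.0: 97.6, 1.1; 25.0: 99.2, 1.6

(standard deviation of a reading: 0.5 percentage points)

- candidate steps: starting material + free catalyst -> free catalyst + target; free catalyst -> spent catalyst
- no earlier run changes the charge of free catalyst; that part of a forecast is a guess

I work with the fraction left, since ln(1/left)/t is the mean decay constant up to t. Early on, the autumn flask and the noon run, at different [starting material], give nearly the same value:

autumn 0.231 /h, noon 0.230 /h

The decay is therefore pseudo-first-order. No run varies the catalyst, so I guess from the candidate step that this constant scales with [free catalyst]. The factor is then the charge ratio times the ratio of the two flasks' mark shares, the mark share being the fraction of charged catalyst still free at 5.0 % conversion.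

The larger charge reaches the mark sooner, so I take its share as no lower, which puts the floor at the charge ratio. Its share cannot exceed one, so the ceiling is the charge ratio over this flask's share. I take that share as at least the whole-run mean, and the autumn constant sags:

0.214 /h / 0.231 /h = 92.4 %, so doubling gives at most 2.16

Taking the sag as steady loss tightens this:

loss 0.0144 /h, mark at 0.222 h, share 99.7 %

On this reckoning, which carries the scatter of the readings and my guess at the order, doubling lies between 2 and 2.01.

The forecast, 2 (1.6 to 2.15) and 5.33 (3.2 to 5.8), stands on the floor of my bracket and says “No run varied the catalyst”.

The flask gives 2.00 on doubling.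

    starting material + free catalyst → free catalyst + target (k = 2.60 /M/min)
    free catalyst → spent catalyst (k = 1.90 × 10⁻⁴ /min)

In this flask at 0.126 d, the half-life of starting material by the making of target is 0.13 d and that of free catalyst by its loss to spent catalyst is 2.5 d, and at 2.50 d starting material stands at 0 % with free catalyst at 50.5 %. At the mark the flask holds 99.8 % of its catalyst free against my mark share of 99.7 %, and at 8.0 mM the charge ratio over that share is 5.35, where the simulation gives 5.34.

Readings and results are simulated from invented constants; scatter was added.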